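**Retrosynthetic overview**
1. The target has no C–C bond outside its two benzene rings, and no ring is formed: both arenes are bought intact, so the strategic bond is the diaryl ether C–O bond.
2. The last C–Br bond (ortho to OH) comes from an amine-directed ortho-bromination of 3,5-dibromo-2-(2-bromophenoxy)phenol.
3. The phenol OH comes from CHO (Baeyer–Villiger/Dakin-type oxidation), so ring A is cheap 3,5-dibromosalicylaldehyde with two bromines already in place.
4. Key disconnection, Ar–O with reversed polarity: ring B enters as a 2-bromophenyl cation equivalent (aryl-λ3-iodane from 1-bromo-2-iodobenzene) and is attacked by the hindered salicylaldehyde phenoxide. This inverts the usual pairing of 2-bromophenoxide with an activated aryl fluoride.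
5. Forward order: iodonium salt → diaryl ether → phenol → bromination.

Assumption: the target is achiral (no stereocentre, no stable stereoaxis), so there is no enantiomer to select; the SMILES is read as 2,3,5-tribromo-6-(2-bromophenoxy)phenol.

**Route**

Step 1
Reactants: 1 1-bromo-2-iodobenzene; 2 1,3,5-trimethoxybenzene
Product: 4 (2-bromophenyl)(2,4,6-trimethoxyphenyl)iodonium p-toluenesulfonate, via 1-bromo-2-[hydroxy(tosyloxy)iodo]benzene 3 (not isolated)
Conditions: mCPBA (1.0 equiv), TsOH·H2O (1.0 equiv), MeCN, 55 °C; then 2, 55 °C → rt; Et2O trituration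
Reagents that add atoms: p-toluenesulfonic acid monohydrate, Cc1ccc(cc1)S(=O)(=O)O.O; mCPBA, OOC(=O)c1cccc(Cl)c1 (its oxygen is in 3 only and leaves as water)
Why: One-pot Koser-type oxidation of the aryl iodide to the λ3-iodane 3, then electrophilic aromatic substitution (iodonium salt formation) on the very electron-rich arene 2, whose three equivalent CH positions give a single salt and whose aryl group later serves as a non-transferring dummy ligand.

Step 2
Reactants: 5 3,5-dibromo-2-hydroxybenzaldehyde; 4 (2-bromophenyl)(2,4,6-trimethoxyphenyl)iodonium p-toluenesulfonate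
Product: 7 3,5-dibromo-2-(2-bromophenoxy)benzaldehyde, via potassium 2,4-dibromo-6-formylphenolate 6 (not isolated)
Conditions: t-BuOK (1.0 equiv), THF, 0 °C; then 4 (1.2 equiv), 50 °C
Reagents that add atoms: potassium tert-butoxide, CC(C)(C)[O-].[K+] (potassium of 6 only; no atoms in 7)
Why: Metal-free O-arylation with a diaryliodonium salt (ligand exchange at iodine(III), then ligand coupling), in which the 2-bromophenyl group acts as an aryl cation equivalent and transfers in preference to the electron-rich trimethoxyphenyl dummy; because the C–O bond forms within the iodane and not by SNAr or metal insertion, the doubly ortho-substituted, weakly nucleophilic phenoxide 6, the free aldehyde and all C–Br bonds are tolerated.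

Step 3
Reactants: 7 3,5-dibromo-2-(2-bromophenoxy)benzaldehyde
Product: 9 3,5-dibromo-2-(2-bromophenoxy)phenol, via 3,5-dibromo-2-(2-bromophenoxy)phenyl formate 8 (not isolated)
Conditions: mCPBA (1.5 equiv), CH2Cl2, rt → 40 °C; then MeOH, cat. HCl, rt
Reagents that add atoms: mCPBA, OOC(=O)c1cccc(Cl)c1
Why: Baeyer–Villiger (Dakin-type) oxidation in which the ortho-aryloxy oxygen favours aryl over hydride migration to give formate 8, which is cleaved by acid-catalysed methanolysis (transesterification) without touching the diaryl ether or the C–Br bonds.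

Step 4
Reactants: 9 3,5-dibromo-2-(2-bromophenoxy)phenol
Product: 10 2,3,5-tribromo-6-(2-bromophenoxy)phenol
Conditions: NBS (1.0 equiv), i-Pr2NH (10 mol%), CH2Cl2, 0 °C
Reagents that add atoms: N-bromosuccinimide, BrN1C(=O)CCC1=O
Why: Amine-mediated ortho-selective electrophilic aromatic bromination (the N-bromoamine formed from NBS is delivered by hydrogen bonding to the carbon next to OH); the only other activated site, C4 para to OH, is wedged between two bromines and ring B is a deactivated aryl ether, so one bromine enters at C6.

**Compound list**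
1 | 1-bromo-2-iodobenzene | Brc1ccccc1I | starting material
2 | 1,3,5-trimethoxybenzene | COc1cc(OC)cc(OC)c1 | starting material
3 | 1-bromo-2-[hydroxy(tosyloxy)iodo]benzene | Cc1ccc(cc1)S(=O)(=O)OI(O)c1ccccc1Br | intermediate
4 | (2-bromophenyl)(2,4,6-trimethoxyphenyl)iodonium p-toluenesulfonate | COc1cc(OC)c([I+]c2ccccc2Br)c(OC)c1.Cc1ccc(cc1)S(=O)(=O)[O-] | intermediate
5 | 3,5-dibromo-2-hydroxybenzaldehyde | O=Cc1cc(Br)cc(Br)c1O | starting material
6 | potassium 2,4-dibromo-6-formylphenolate | O=Cc1cc(Br)cc(Br)c1[O-].[K+] | intermediate
7 | 3,5-dibromo-2-(2-bromophenoxy)benzaldehyde | O=Cc1cc(Br)cc(Br)c1Oc1ccccc1Br | intermediate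
8 | 3,5-dibromo-2-(2-bromophenoxy)phenyl formate | O=COc1cc(Br)cc(Br)c1Oc1ccccc1Br | intermediate
9 | 3,5-dibromo-2-(2-bromophenoxy)phenol | Oc1cc(Br)cc(Br)c1Oc1ccccc1Br | intermediate
10 | 2,3,5-tribromo-6-(2-bromophenoxy)phenol | Oc1c(Br)c(Br)cc(Br)c1Oc1ccccc1Br | target

**Step count and risks**
Total steps: 4. Longest linear sequence: 4 steps (1 → 4 → 7 → 9 → 10).

The three steps most likely to fail are step 2 (highest risk), step 4 and step 3.

Step 2 risk: the phenoxide 6 is acidic, flanked by CHO and Br, and may couple sluggishly with the iodane. The fallback sets out from 5 and 1 and returns at 7. It replaces the iodane by a copper-catalysed Ullmann ether coupling of the aryl iodide itself: 5, 1 (1.5 equiv), CuI (10 mol%), picolinic acid (20 mol%), K3PO4, DMSO, 80–90 °C. The C–I bond of 1 reacts with copper far faster than any C–Br bond, the phenoxide formed on the way is 6, and 7 is obtained directly; no new compound is made.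

Step 3 risk: with two bromines on the migrating ring, hydride migration could compete and give the benzoic acid. The fallback sets out from 4 and returns at 9, so it also bypasses step 2. The latent hydroxyl is carried as a methyl ether instead of an aldehyde. Purchased 2,4-dibromo-6-methoxyphenol F1 is deprotonated (t-BuOK, THF, 0 °C) to potassium 2,4-dibromo-6-methoxyphenolate F2. Arylation of this more nucleophilic phenoxide with 4 at 40 °C gives 1,5-dibromo-2-(2-bromophenoxy)-3-methoxybenzene F3. BBr3 (CH2Cl2, −78 °C → rt) cleaves only the methyl ether, via dibromo[3,5-dibromo-2-(2-bromophenoxy)phenoxy]borane F4, and aqueous work-up gives 9.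

Step 4 risk: some bromination para to OH, or double bromination, would give isomers that are hard to separate. The fallback sets out from 4 and returns at 10. It places every bromine before the ether bond is made. Purchased 2-bromo-6-hydroxybenzaldehyde F5 is dibrominated (Br2, NaOAc, AcOH, rt; OH directs ortho/para and CHO meta to the same two carbons) to 2,3,5-tribromo-6-hydroxybenzaldehyde F6. t-BuOK converts it into potassium 3,4,6-tribromo-2-formylphenolate F7, which is arylated with 4 as in step 2 to 2,3,5-tribromo-6-(2-bromophenoxy)benzaldehyde F8. mCPBA in CH2Cl2 gives 2,3,5-tribromo-6-(2-bromophenoxy)phenyl formate F9, and acid-catalysed methanolysis as in step 3 delivers 10.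

**Further compounds**
F0 | step 2 | none | none
F1 | step 3 | 2,4-dibromo-6-methoxyphenol | COc1cc(Br)cc(Br)c1O
F2 | step 3 | potassium 2,4-dibromo-6-methoxyphenolate | COc1cc(Br)cc(Br)c1[O-].[K+]
F3 | step 3 | 1,5-dibromo-2-(2-bromophenoxy)-3-methoxybenzene | COc1cc(Br)cc(Br)c1Oc1ccccc1Br
F4 | step 3 | dibromo[3,5-dibromo-2-(2-bromophenoxy)phenoxy]borane | BrB(Br)Oc1cc(Br)cc(Br)c1Oc1ccccc1Br
F5 | step 4 | 2-bromo-6-hydroxybenzaldehyde | O=Cc1c(O)cccc1Br
F6 | step 4 | 2,3,5-tribromo-6-hydroxybenzaldehyde | O=Cc1c(O)c(Br)cc(Br)c1Br
F7 | step 4 | potassium 3,4,6-tribromo-2-formylphenolate | O=Cc1c([O-])c(Br)cc(Br)c1Br.[K+]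
F8 | step 4 | 2,3,5-tribromo-6-(2-bromophenoxy)benzaldehyde | O=Cc1c(Oc2ccccc2Br)c(Br)cc(Br)c1Br
F9 | step 4 | 2,3,5-tribromo-6-(2-bromophenoxy)phenyl formate | O=COc1c(Oc2ccccc2Br)c(Br)cc(Br)c1Br
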